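**Retrosynthetic overview**

- The route rests on ring A: C5, C6, C7 and C8 each carry oxygen (5-OH, 6-OMe, 7-OH, 8-OMe) on a benzo ring fused to pyranone ring C through C4a–C8a.
- Ring A is made last, from a squarate: C4a–C5 by Grignard addition of a C5-metallated pyranone to tert-butyl methyl squarate, and C8–C8a by thermal ring expansion of the resulting 4-pyranonylcyclobutenone.
- The four squarate carbons become C5–C8 with their oxygens already told apart: OMOM (C5), OMe (C6), OtBu (C7), free OH (C8).
- Ring C is closed earlier by iodocyclization of an enaminodiketone, so iodine enters at C5 without halogenating the electron-rich ring B.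
- Order of rings: B (from isovanillin benzyl ether), then C, then A. The end game is O-methylation at C8, acidolysis, and hydrogenolysis.

Key step: step 11

Remark: 3-(benzyloxy)-4-methoxybenzaldehyde is taken as a purchasable form of isovanillin. The stereocentres met on the way (C2 of 10–12, C4 of 19 and 20, C8a of 22) are formed without control, are all racemic and are erased by step 11; the target has none.

**Route**

Step 1
Reactants: 1 3-(benzyloxy)-4-methoxybenzaldehyde
Product: 3 3-(benzyloxy)-4-methoxyphenol, via aryl formate 2 (not isolated)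
Conditions: mCPBA, CH2Cl2, 0 °C → rt; then K2CO3 (cat.), MeOH, rt
Reagents that add atoms: 3-chloroperoxybenzoic acid, O=C(OO)c1cccc(Cl)c1
Why: Baeyer–Villiger oxidation of an electron-rich benzaldehyde, in which the para-methoxy aryl group migrates to give the formate, followed by base-catalysed methanolysis.

Step 2
Reactants: 3 3-(benzyloxy)-4-methoxyphenol
Product: 4 2,4-bis(benzyloxy)-1-methoxybenzene
Conditions: BnBr, K2CO3, DMF, rt
Reagents that add atoms: benzyl bromide, BrCc1ccccc1
Why: Williamson ether synthesis on the phenoxide, which leaves the future 2'- and 4'-oxygens of ring B as benzyl ethers and the 5'-oxygen as the methyl ether.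

Step 3
Reactants: 4 2,4-bis(benzyloxy)-1-methoxybenzene
Product: 5 1,5-bis(benzyloxy)-2-bromo-4-methoxybenzene
Conditions: NBS, MeCN, 0 °C
Reagents that add atoms: N-bromosuccinimide, O=C1CCC(=O)N1Br
Why: Electrophilic aromatic bromination should go to the one position that is para to one benzyloxy group, ortho to the other and not flanked by two substituents, which is the future C1' of ring B.

Step 4
Reactants: 5 1,5-bis(benzyloxy)-2-bromo-4-methoxybenzene; 6 N,2-dimethoxy-N-methylacetamide
Product: 8 1-[2,4-bis(benzyloxy)-5-methoxyphenyl]-2-methoxyethan-1-one, via aryllithium 7 (not isolated)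
Conditions: n-BuLi, THF, −78 °C; then 6, −78 → 0 °C; 1 M HCl
Reagents that add atoms: none
Why: Bromine–lithium exchange followed by Weinreb ketone synthesis, in which the chelated tetrahedral adduct holds until work-up so that the ketone cannot take up a second aryllithium.

Step 5
Reactants: 8 1-[2,4-bis(benzyloxy)-5-methoxyphenyl]-2-methoxyethan-1-one; 9 (E)-3-ethoxyprop-2-enoyl chloride
Product: 11 (4E)-1-[2,4-bis(benzyloxy)-5-methoxyphenyl]-5-(dimethylamino)-2-methoxypent-4-ene-1,3-dione (racemic), via ethoxyenone diketone 10 (not isolated)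
Conditions: LiN(SiMe3)2 (2.2 equiv), THF, −78 °C; 9; AcOH; then Me2NH (2 M in THF), rt
Reagents that add atoms: dimethylamine, CNC
Why: Claisen-type C-acylation of the chelated lithium enolate of an α-methoxy ketone by the acid chloride (the second equivalent of base takes up the acidic diketone), followed by conjugate addition–elimination of dimethylamine at the β-ethoxy enone; the methine centre forms as a racemate and is erased in step 6.

Step 6
Reactants: 11 (4E)-1-[2,4-bis(benzyloxy)-5-methoxyphenyl]-5-(dimethylamino)-2-methoxypent-4-ene-1,3-dione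
Product: 13 2-[2,4-bis(benzyloxy)-5-methoxyphenyl]-5-iodo-3-methoxy-4H-pyran-4-one, via iodoenaminone 12 (not isolated)
Conditions: I2 (1.2 equiv), CHCl3, rt
Reagents that add atoms: iodine, II
Why: Halogenative cyclization of a β-enaminone, the reaction type used to make 3-iodochromones, in which the enaminone α-carbon (far more nucleophilic than the acyl-deactivated ring B) takes up iodine and the enol oxygen of the aryl ketone then adds to the iminium carbon and expels dimethylamine, so that ring C closes with iodine already at C5.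

Step 7
Reactants: 14 3,4-dimethoxycyclobut-3-ene-1,2-dione (dimethyl squarate)
Product: 16 3-hydroxy-4-methoxycyclobut-3-ene-1,2-dione, via sodium monomethyl squarate 15 (not isolated)
Conditions: NaOH (1.0 equiv), MeOH, 0 °C → rt; then HCl (1.0 equiv, in dioxane)
Reagents that add atoms: sodium hydroxide, [Na+].[OH-]
Why: Semi-saponification by addition–elimination of hydroxide at one vinylogous ester carbon, which should stop at the monoester because its delocalized anion resists a second attack.

Step 8
Reactants: 16 3-hydroxy-4-methoxycyclobut-3-ene-1,2-dione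
Product: 17 3-tert-butoxy-4-methoxycyclobut-3-ene-1,2-dione
Conditions: Cl3CC(=NH)OtBu, CH2Cl2/cyclohexane, rt
Reagents that add atoms: tert-butyl 2,2,2-trichloroacetimidate, CC(C)(C)OC(=N)C(Cl)(Cl)Cl
Why: O-tert-butylation of a strong vinylogous acid by the trichloroacetimidate (self-promoted ionization to the tert-butyl cation and capture by the squarate monoanion), which can lead to only one mixed 1,2-diester.

Step 9
Reactants: 13 2-[2,4-bis(benzyloxy)-5-methoxyphenyl]-5-iodo-3-methoxy-4H-pyran-4-one; 17 3-tert-butoxy-4-methoxycyclobut-3-ene-1,2-dione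
Product: 19 4-{6-[2,4-bis(benzyloxy)-5-methoxyphenyl]-5-methoxy-4-oxo-4H-pyran-3-yl}-2-tert-butoxy-4-hydroxy-3-methoxycyclobut-2-en-1-one (racemic), via pyranonylmagnesium chloride 18 (not isolated)
Conditions: iPrMgCl·LiCl (1.05 equiv), THF, −78 °C; then 17, −78 → −40 °C; aq. NH4Cl
Reagents that add atoms: none
Why: Iodine–magnesium exchange gives a pyranonyl Grignard reagent that should hold at −78 °C (a lithium analogue would fragment by β-elimination of the ring oxygen) and adds 1,2 to the squarate carbonyl next to the methoxy-bearing carbon, which is not shielded by the tert-butoxy group and is the less deactivated one because the twisted tert-butoxy oxygen is the weaker vinylogous donor; the carbinol centre forms as a racemate and disappears in step 11.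

Step 10
Reactants: 19 4-{6-[2,4-bis(benzyloxy)-5-methoxyphenyl]-5-methoxy-4-oxo-4H-pyran-3-yl}-2-tert-butoxy-4-hydroxy-3-methoxycyclobut-2-en-1-one
Product: 20 4-{6-[2,4-bis(benzyloxy)-5-methoxyphenyl]-5-methoxy-4-oxo-4H-pyran-3-yl}-2-tert-butoxy-3-methoxy-4-(methoxymethoxy)cyclobut-2-en-1-one (racemic)
Conditions: MOMCl, iPr2NEt, Bu4NI (cat.), CH2Cl2, 0 → 40 °C
Reagents that add atoms: chloromethyl methyl ether, COCCl
Why: Methoxymethyl ether formation on the tertiary carbinol under amine base caps the future C5 oxygen, so that the ring expansion delivers one free phenol only (C8) and not an air-sensitive hydroquinone.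

Step 11
Reactants: 20 4-{6-[2,4-bis(benzyloxy)-5-methoxyphenyl]-5-methoxy-4-oxo-4H-pyran-3-yl}-2-tert-butoxy-3-methoxy-4-(methoxymethoxy)cyclobut-2-en-1-one
Product: 23 2-[2,4-bis(benzyloxy)-5-methoxyphenyl]-7-tert-butoxy-8-hydroxy-3,6-dimethoxy-5-(methoxymethoxy)-4H-chromen-4-one, via dienylketene 21 (not isolated), via cyclohexadienone 22 (not isolated)
Conditions: degassed p-xylene, 138 °C, Ar
Reagents that add atoms: none
Why: Heating opens the cyclobutenone by conrotatory four-electron electrocyclic cleavage of the C1–C4 bond to dienylketene 21, and a disrotatory six-electron electrocyclization then joins the ketene carbon to pyranone C6 (the new C8–C8a bond) to give cyclohexadienone 22, which enolizes to the C8 phenol. This is the Moore rearrangement of 4-aryl- and 4-heteroaryl-4-oxycyclobutenones to fused hydroquinone monoethers, applied here to a 4-pyranon-3-yl group. Ring A, a six-membered carbocycle, is closed by this 6π-electrocyclization onto the C5=C6 bond of ring C, and rings B and C are not touched. No stereocentre remains, since the carbinol carbon of 20 becomes aromatic C5 and the sp3 C8a of 22 is lost on enolization. The step needs torquoselectivity, which the lone-pair donor oxygen (methoxymethoxy) on C4 should secure by rotating outward so that the pyranonyl group turns inward and sits cis to the ketene; the site of closure is fixed because C6 is the only hydrogen-bearing carbon next to the point of attachment, the other neighbour being the C4 carbonyl carbon. The four oxygens of ring A arrive told apart: C5 as the acetal, C6 as the methyl ether, C7 as the tert-butyl ether and C8 as the free phenol.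

Step 12
Reactants: 23 2-[2,4-bis(benzyloxy)-5-methoxyphenyl]-7-tert-butoxy-8-hydroxy-3,6-dimethoxy-5-(methoxymethoxy)-4H-chromen-4-one
Product: 24 2-[2,4-bis(benzyloxy)-5-methoxyphenyl]-7-tert-butoxy-3,6,8-trimethoxy-5-(methoxymethoxy)-4H-chromen-4-one
Conditions: MeI, K2CO3, DMF, rt
Reagents that add atoms: iodomethane, CI
Why: Williamson methylation of the only free hydroxyl, the C8 phenol, fixes the 8-methoxy group while C5 and C7 stay masked.

Step 13
Reactants: 24 2-[2,4-bis(benzyloxy)-5-methoxyphenyl]-7-tert-butoxy-3,6,8-trimethoxy-5-(methoxymethoxy)-4H-chromen-4-one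
Product: 25 2-[2,4-bis(benzyloxy)-5-methoxyphenyl]-5,7-dihydroxy-3,6,8-trimethoxy-4H-chromen-4-one
Conditions: CF3CO2H/CH2Cl2/H2O, 0 °C → rt
Reagents that add atoms: none
Why: Acidolysis cleaves the methoxymethyl acetal at C5 and the tert-butyl aryl ether at C7 (loss of the tert-butyl cation as isobutene), while methyl and benzyl aryl ethers should withstand trifluoroacetic acid at room temperature.

Step 14
Reactants: 25 2-[2,4-bis(benzyloxy)-5-methoxyphenyl]-5,7-dihydroxy-3,6,8-trimethoxy-4H-chromen-4-one
Product: 26 2-(2,4-dihydroxy-5-methoxyphenyl)-5,7-dihydroxy-3,6,8-trimethoxy-4H-chromen-4-one (5,7,2',4'-tetrahydroxy-3,6,8,5'-tetramethoxyflavone)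
Conditions: H2 (1 atm), Pd/C, EtOAc/MeOH, rt
Reagents that add atoms: none
Why: Hydrogenolysis of the two benzyl aryl ethers over palladium on carbon should leave the tetrasubstituted C2=C3 bond of the flavone and the methyl ethers untouched.

**Compound list**

1 | 3-(benzyloxy)-4-methoxybenzaldehyde | COc1ccc(C=O)cc1OCc1ccccc1 | starting material
2 | 3-(benzyloxy)-4-methoxyphenyl formate | COc1ccc(OC=O)cc1OCc1ccccc1 | intermediate
3 | 3-(benzyloxy)-4-methoxyphenol | COc1ccc(O)cc1OCc1ccccc1 | intermediate
4 | 2,4-bis(benzyloxy)-1-methoxybenzene | COc1ccc(OCc2ccccc2)cc1OCc1ccccc1 | intermediate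
5 | 1,5-bis(benzyloxy)-2-bromo-4-methoxybenzene | COc1cc(Br)c(OCc2ccccc2)cc1OCc1ccccc1 | intermediate
6 | N,2-dimethoxy-N-methylacetamide | COCC(=O)N(C)OC | starting material
7 | [2,4-bis(benzyloxy)-5-methoxyphenyl]lithium | [Li]c1cc(OC)c(OCc2ccccc2)cc1OCc1ccccc1 | intermediate
8 | 1-[2,4-bis(benzyloxy)-5-methoxyphenyl]-2-methoxyethan-1-one | COCC(=O)c1cc(OC)c(OCc2ccccc2)cc1OCc1ccccc1 | intermediate
9 | (E)-3-ethoxyprop-2-enoyl chloride | CCO/C=C/C(=O)Cl | starting material
10 | (4E)-1-[2,4-bis(benzyloxy)-5-methoxyphenyl]-5-ethoxy-2-methoxypent-4-ene-1,3-dione (racemic) | CCO/C=C/C(=O)C(OC)C(=O)c1cc(OC)c(OCc2ccccc2)cc1OCc1ccccc1 | intermediate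
11 | (4E)-1-[2,4-bis(benzyloxy)-5-methoxyphenyl]-5-(dimethylamino)-2-methoxypent-4-ene-1,3-dione (racemic) | CN(C)/C=C/C(=O)C(OC)C(=O)c1cc(OC)c(OCc2ccccc2)cc1OCc1ccccc1 | intermediate
12 | (4Z)-1-[2,4-bis(benzyloxy)-5-methoxyphenyl]-5-(dimethylamino)-4-iodo-2-methoxypent-4-ene-1,3-dione (racemic) | CN(C)/C=C(\I)C(=O)C(OC)C(=O)c1cc(OC)c(OCc2ccccc2)cc1OCc1ccccc1 | intermediate
13 | 2-[2,4-bis(benzyloxy)-5-methoxyphenyl]-5-iodo-3-methoxy-4H-pyran-4-one | COc1c(-c2cc(OC)c(OCc3ccccc3)cc2OCc2ccccc2)occ(I)c1=O | intermediate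
14 | 3,4-dimethoxycyclobut-3-ene-1,2-dione (dimethyl squarate) | COC1=C(OC)C(=O)C1=O | starting material
15 | sodium 2-methoxy-3,4-dioxocyclobut-1-en-1-olate | COC1=C([O-])C(=O)C1=O.[Na+] | intermediate
16 | 3-hydroxy-4-methoxycyclobut-3-ene-1,2-dione | COC1=C(O)C(=O)C1=O | intermediate
17 | 3-tert-butoxy-4-methoxycyclobut-3-ene-1,2-dione | COC1=C(OC(C)(C)C)C(=O)C1=O | intermediate
18 | {6-[2,4-bis(benzyloxy)-5-methoxyphenyl]-5-methoxy-4-oxo-4H-pyran-3-yl}magnesium chloride (LiCl complex) | COc1c(-c2cc(OC)c(OCc3ccccc3)cc2OCc2ccccc2)occ([Mg]Cl)c1=O | intermediate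
19 | 4-{6-[2,4-bis(benzyloxy)-5-methoxyphenyl]-5-methoxy-4-oxo-4H-pyran-3-yl}-2-tert-butoxy-4-hydroxy-3-methoxycyclobut-2-en-1-one (racemic) | O=C1C(OC(C)(C)C)=C(OC)C1(O)c1coc(-c2cc(OC)c(OCc3ccccc3)cc2OCc2ccccc2)c(OC)c1=O | intermediate
20 | 4-{6-[2,4-bis(benzyloxy)-5-methoxyphenyl]-5-methoxy-4-oxo-4H-pyran-3-yl}-2-tert-butoxy-3-methoxy-4-(methoxymethoxy)cyclobut-2-en-1-one (racemic) | O=C1C(OC(C)(C)C)=C(OC)C1(OCOC)c1coc(-c2cc(OC)c(OCc3ccccc3)cc2OCc2ccccc2)c(OC)c1=O | intermediate
21 | (3Z)-4-{6-[2,4-bis(benzyloxy)-5-methoxyphenyl]-5-methoxy-4-oxo-4H-pyran-3-yl}-2-tert-butoxy-3-methoxy-4-(methoxymethoxy)buta-1,3-dien-1-one (pyranonyl cis to the ketene carbon) | O=C=C(OC(C)(C)C)/C(OC)=C(/OCOC)c1coc(-c2cc(OC)c(OCc3ccccc3)cc2OCc2ccccc2)c(OC)c1=O | intermediate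
22 | 2-[2,4-bis(benzyloxy)-5-methoxyphenyl]-7-tert-butoxy-3,6-dimethoxy-5-(methoxymethoxy)-8aH-chromene-4,8-dione (racemic) | O=C1C(OC(C)(C)C)=C(OC)C(OCOC)=C2C(=O)C(OC)=C(c3cc(OC)c(OCc4ccccc4)cc3OCc3ccccc3)OC12 | intermediate
23 | 2-[2,4-bis(benzyloxy)-5-methoxyphenyl]-7-tert-butoxy-8-hydroxy-3,6-dimethoxy-5-(methoxymethoxy)-4H-chromen-4-one | COCOc1c(OC)c(OC(C)(C)C)c(O)c2oc(-c3cc(OC)c(OCc4ccccc4)cc3OCc3ccccc3)c(OC)c(=O)c12 | intermediate
24 | 2-[2,4-bis(benzyloxy)-5-methoxyphenyl]-7-tert-butoxy-3,6,8-trimethoxy-5-(methoxymethoxy)-4H-chromen-4-one | COCOc1c(OC)c(OC(C)(C)C)c(OC)c2oc(-c3cc(OC)c(OCc4ccccc4)cc3OCc3ccccc3)c(OC)c(=O)c12 | intermediate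
25 | 2-[2,4-bis(benzyloxy)-5-methoxyphenyl]-5,7-dihydroxy-3,6,8-trimethoxy-4H-chromen-4-one | COc1c(O)c(OC)c2oc(-c3cc(OC)c(OCc4ccccc4)cc3OCc3ccccc3)c(OC)c(=O)c2c1O | intermediate
26 | 2-(2,4-dihydroxy-5-methoxyphenyl)-5,7-dihydroxy-3,6,8-trimethoxy-4H-chromen-4-one | COc1cc(-c2oc3c(OC)c(O)c(OC)c(O)c3c(=O)c2OC)c(O)cc1O | target

**Step count**

Total: 14 steps. Longest linear sequence: 12 steps (steps 1–6 and 9–14); steps 7 and 8 form the squarate branch.

**Steps most likely to fail**

1. Step 9. What may go wrong is poor discrimination between the two carbonyl groups of the mixed squarate, so that attack next to the tert-butoxy-bearing carbon gives the constitutional isomer with the two alkoxy groups exchanged; the magnesiated pyranone may also decay by ring-opening β-elimination before it adds. The fallback sets out from 13 (through its Grignard reagent 18) and comes back at 20. Reagent 18 is added at −78 °C to purchased 3,4-di-tert-butoxycyclobut-3-ene-1,2-dione, whose two carbonyl groups are equivalent, which should give 4-{6-[2,4-bis(benzyloxy)-5-methoxyphenyl]-5-methoxy-4-oxo-4H-pyran-3-yl}-2,3-di-tert-butoxy-4-hydroxycyclobut-2-en-1-one F1. MOMCl and iPr2NEt should convert it into 4-{6-[2,4-bis(benzyloxy)-5-methoxyphenyl]-5-methoxy-4-oxo-4H-pyran-3-yl}-2,3-di-tert-butoxy-4-(methoxymethoxy)cyclobut-2-en-1-one F2. NaOMe (catalytic) in MeOH/THF at 0 °C should then exchange only the tert-butoxy group on the vinylogous ester carbon C3 by conjugate addition–elimination, since the enol ether at C2 is inert to alkoxide, and this gives 20 with the regiochemistry fixed by construction.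

2. Step 11. What may go wrong is decay of the ketene before it closes: wrong-way rotation of the acetal-bearing carbon, thermal loss of isobutene from the tert-butyl ether, or slow closure onto the electron-poor C6 of the pyranone. The fallback sets out from 19 and comes back at 25. The free carbinol 19, the classical hydroxy substrate of this ring expansion with the strongest outward-rotating donor, is heated in degassed toluene or xylene and should give the hydroquinone 2-[2,4-bis(benzyloxy)-5-methoxyphenyl]-7-tert-butoxy-5,8-dihydroxy-3,6-dimethoxy-4H-chromen-4-one F3. Under argon, MeI (1.0 equiv) and K2CO3 in acetone should methylate only the 8-hydroxyl, because the 5-hydroxyl is held by a hydrogen bond to the C4 carbonyl, to give 2-[2,4-bis(benzyloxy)-5-methoxyphenyl]-7-tert-butoxy-5-hydroxy-3,6,8-trimethoxy-4H-chromen-4-one F4. Trifluoroacetic acid in CH2Cl2 then removes the tert-butyl group and gives 25.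

3. Step 6. What may go wrong is iodination of the enaminone without ring closure, because the 2-methoxy-1,3-dicarbonyl unit enolizes reluctantly, or cleavage of the diketone by the liberated amine. The fallback sets out from 11 and comes back at 13. Acid (CF3CO2H, CH2Cl2, rt) should cyclize 11 with loss of dimethylamine to 2-[2,4-bis(benzyloxy)-5-methoxyphenyl]-3-methoxy-4H-pyran-4-one F5. This is then iodinated at C5 with I2 and pyridine in CH2Cl2, the nucleophile-promoted α-iodination known for cyclic enones and 2,3-dihydro-4-pyranones, which does not rely on an electrophile strong enough to attack ring B, to give 13.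

**Further compounds**

F1 | step 9 | 4-{6-[2,4-bis(benzyloxy)-5-methoxyphenyl]-5-methoxy-4-oxo-4H-pyran-3-yl}-2,3-di-tert-butoxy-4-hydroxycyclobut-2-en-1-one (racemic) | O=C1C(OC(C)(C)C)=C(OC(C)(C)C)C1(O)c1coc(-c2cc(OC)c(OCc3ccccc3)cc2OCc2ccccc2)c(OC)c1=O
F2 | step 9 | 4-{6-[2,4-bis(benzyloxy)-5-methoxyphenyl]-5-methoxy-4-oxo-4H-pyran-3-yl}-2,3-di-tert-butoxy-4-(methoxymethoxy)cyclobut-2-en-1-one (racemic) | O=C1C(OC(C)(C)C)=C(OC(C)(C)C)C1(OCOC)c1coc(-c2cc(OC)c(OCc3ccccc3)cc2OCc2ccccc2)c(OC)c1=O
F3 | step 11 | 2-[2,4-bis(benzyloxy)-5-methoxyphenyl]-7-tert-butoxy-5,8-dihydroxy-3,6-dimethoxy-4H-chromen-4-one | Oc1c(OC)c(OC(C)(C)C)c(O)c2oc(-c3cc(OC)c(OCc4ccccc4)cc3OCc3ccccc3)c(OC)c(=O)c12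
F4 | step 11 | 2-[2,4-bis(benzyloxy)-5-methoxyphenyl]-7-tert-butoxy-5-hydroxy-3,6,8-trimethoxy-4H-chromen-4-one | Oc1c(OC)c(OC(C)(C)C)c(OC)c2oc(-c3cc(OC)c(OCc4ccccc4)cc3OCc3ccccc3)c(OC)c(=O)c12
F5 | step 6 | 2-[2,4-bis(benzyloxy)-5-methoxyphenyl]-3-methoxy-4H-pyran-4-one | COc1c(-c2cc(OC)c(OCc3ccccc3)cc2OCc2ccccc2)occc1=O
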